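## Retrosynthetic overview
1. Final step: mono-oxidation of a C2-symmetric (3R,3'R)-diol. The two carbinols are homotopic, so only one keto-alcohol can form.
2. Central CH2–CH2 bond: Ti(III) reductive homocoupling of a single bicyclic allylic bromide, so both halves come from one monomer.
3. Tetrasubstituted C(Me)=C(CH2Br) unit: from a bicyclic β-keto ester by enol triflate/Me2CuLi, DIBAL-H and Appel bromination.
4. Both rings of the monomer form in one diepoxide cascade. The oxepane C–O bond forms first (epoxonium ion), then a silyl enol ether closes the cyclohexanone C–C bond.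
5. Acyclic diepoxide: geraniol (Sharpless AE sets C5a/C9a, Shi epoxidation sets C3) plus the methyl acetoacetate dianion.

Assumption: I read the SMILES as (3R,5aS,9aS) for the carbinol half and (5aS,9aS) for the ketone half. Both halves are trans-fused and the 3-OH is cis to the angular methyl. Bicycles use 1-benzoxepine numbering (O1, C2, C3, C4, C5, C5a, C6–C9, C9a).

## Route

**Step 1**
Reactants: 1, geraniol
Product: 2, (2S,3S)-2,3-epoxygeraniol
Conditions: Ti(OiPr)4 (5 mol %), L-(+)-DET (7.5 mol %), t-BuOOH, 4 Å MS, CH2Cl2, −20 °C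
Reagents that add atoms: tert-butyl hydroperoxide, CC(C)(C)OO (one O)
Why: The Katsuki–Sharpless asymmetric epoxidation is hydroxyl-directed, so only the allylic alkene reacts, and L-(+)-tartrate gives the (2S,3S)-epoxide that becomes C9a and C5a.

**Step 2**
Reactants: 2
Product: 3, (2S,3S,6R)-2,3:6,7-diepoxygeraniol
Conditions: D-fructose-derived Shi ketone (30 mol %), Oxone, K2CO3, Bu4NHSO4, MeCN–DMM/aq. Na2B4O7–EDTA (pH ≈ 10.5), 0 °C
Reagents that add atoms: Oxone (KHSO5), [K+].[O-]S(=O)(=O)OO (one O)
Why: In the Shi asymmetric epoxidation the chiral dioxirane (spiro transition state) converts the Me2C=CH– alkene to the (R)-epoxide under catalyst control, which sets the future C3.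

**Step 3**
Reactants: 3
Product: 4, diepoxy iodide (2R,3S)-2-(iodomethyl)-3-methyl-3-{2-[(2R)-3,3-dimethyloxiran-2-yl]ethyl}oxirane (same geometry as 3; C2 becomes R only through CIP priority)
Conditions: I2, PPh3, imidazole, THF, 0 °C, dark
Reagents that add atoms: iodine, II
Why: This Appel-type (Garegg–Samuelsson) iodination is an SN2 reaction at the primary carbinol, and the imidazole buffer protects both epoxides, so no stereocentre is touched.

**Step 4**
Reactants: 4; 5, methyl acetoacetate
Product: 6, methyl (2Z)-3-(TBSO)-5-[(2S,3S)-3-{2-[(2R)-3,3-dimethyloxiran-2-yl]ethyl}-3-methyloxiran-2-yl]pent-2-enoate (E/Z is inconsequential)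
Conditions: 5 (1.3 equiv), NaH then n-BuLi, THF, 0 °C; 4, −78 → −10 °C; then TBSCl, DMPU, → rt; Et3N-deactivated SiO2
Reagents that add atoms: methyl acetoacetate, COC(=O)CC(C)=O; TBSCl, CC(C)(C)[Si](C)(C)Cl
Why: In this Huckin–Weiler dianion γ-alkylation the terminal carbanion displaces the primary iodide faster than it opens a trisubstituted epoxide, and in-situ O-silylation traps the enolate before it can attack the neighbouring epoxide.

**Step 5**
Reactants: 6
Product: 7, methyl (3R,5aS,9aS)-3-(TBSO)-2,2,5a-trimethyl-7-oxodecahydro-1-benzoxepine-6-carboxylate (C6 epimers/enol, inconsequential)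
Conditions: TBSOTf (1.1 equiv), 2,6-di-tert-butyl-4-methylpyridine, CH2Cl2, −78 → −40 °C; aq. NaHCO3
Reagents that add atoms: TBSOTf, CC(C)(C)[Si](C)(C)OS(=O)(=O)C(F)(F)F. It silylates O3 while the enol TBS is released as TBSOTf, so the step is a net isomerisation.
Why: This is a biomimetic tandem oxa-/carbacyclisation in which the silylated terminal epoxide is opened at its tertiary carbon by the internal epoxide oxygen (C3–O intact, 3R kept), and the enol-silane carbon then opens the resulting epoxonium anti at tertiary C5a (inversion; C9a–O intact) to give the trans-fused bicycle.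

**Step 6**
Reactants: 7
Product: 8, enol triflate methyl (3R,5aS,9aS)-3-(TBSO)-2,2,5a-trimethyl-7-(triflyloxy)-2,3,4,5,5a,8,9,9a-octahydro-1-benzoxepine-6-carboxylate
Conditions: NaH, THF, 0 °C; PhNTf2, 0 °C → rt
Reagents that add atoms: N-phenyl-bis(triflimide), O=S(=O)(N(c1ccccc1)S(=O)(=O)C(F)(F)F)C(F)(F)F
Why: O-triflation of the β-keto ester enolate can only place the double bond at C6=C7, which fixes the alkene regiochemistry.

**Step 7**
Reactants: 8
Product: 9, methyl (3R,5aS,9aS)-3-(TBSO)-2,2,5a,7-tetramethyl-2,3,4,5,5a,8,9,9a-octahydro-1-benzoxepine-6-carboxylate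
Conditions: Me2CuLi (MeLi, CuI), Et2O, −78 → −10 °C
Reagents that add atoms: lithium dimethylcuprate, [Li+].C[Cu-]C (one CH3)
Why: The McMurry–Scott/Weiler cuprate coupling (addition–elimination at the unhindered C7) replaces OTf by methyl, a sequence used on the analogous drimane β-keto esters.

**Step 8**
Reactants: 9
Product: 10, [(3R,5aS,9aS)-3-(TBSO)-2,2,5a,7-tetramethyl-2,3,4,5,5a,8,9,9a-octahydro-1-benzoxepin-6-yl]methanol
Conditions: DIBAL-H (3 equiv), CH2Cl2, −78 → 0 °C; Rochelle salt
Reagents that add atoms: none
Why: DIBAL-H performs a 1,2-reduction of the hindered enoate to the allylic alcohol and leaves the TBS ether, the oxepane and the alkene untouched.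

**Step 9**
Reactants: 10
Product: 11, (3R,5aS,9aS)-6-(bromomethyl)-3-(TBSO)-2,2,5a,7-tetramethyl-2,3,4,5,5a,8,9,9a-octahydro-1-benzoxepine
Conditions: CBr4, PPh3, CH2Cl2, −20 → 0 °C; used promptly
Reagents that add atoms: carbon tetrabromide, BrC(Br)(Br)Br (one Br)
Why: The Appel bromination is neutral, so the primary allylic alcohol is substituted without allylic transposition or silyl loss.

**Step 10**
Reactants: 11 (2 molecules)
Product: 12, 1,2-bis[(3R,5aS,9aS)-3-(TBSO)-2,2,5a,7-tetramethyl-2,3,4,5,5a,8,9,9a-octahydro-1-benzoxepin-6-yl]ethane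
Conditions: Cp2TiCl2 (20 mol %), Mn dust, degassed THF, rt
Reagents that add atoms: none
Why: In this Cp2TiCl-catalysed Wurtz-type homocoupling the allyl radical/allyl-Ti species couples α,α' because the γ-carbon is fully substituted (the β-onoceradiene precedent), and any minor enantiomer ends up in separable hetero-dimers.

**Step 11**
Reactants: 12
Product: 13, C2-symmetric (3R,3'R)-diol
Conditions: TBAF, THF, 60 °C
Reagents that add atoms: none
Why: Fluoride desilylation under non-acidic conditions avoids cationic cyclisation or migration of the two tetrasubstituted alkenes.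

**Step 12**
Reactants: 13
Product: 14, target
Conditions: Dess–Martin periodinane (1.0 equiv), NaHCO3, CH2Cl2, 0 °C; chromatography, recovered 13 recycled
Reagents that add atoms: none
Why: Statistical Dess–Martin mono-oxidation of homotopic carbinols gives a single keto-alcohol (50 % ceiling per pass) and leaves the remaining 3R centre untouched.

Stereocentre ledger:
- C9a and C5a of both halves are set in step 1. C5a is then inverted stereospecifically in step 5.
- C3 is set in step 2.
- No later step breaks a bond at any of these centres.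

## Compound list
| No. | Name | SMILES | Role |
|---|---|---|---|
| 1 | geraniol | CC(C)=CCC/C(C)=C/CO | starting material |
| 2 | (2S,3S)-2,3-epoxygeraniol | OC[C@@H]1O[C@@]1(C)CCC=C(C)C | intermediate |
| 3 | (2S,3S,6R)-2,3:6,7-diepoxygeraniol | OC[C@@H]1O[C@@]1(C)CC[C@H]1OC1(C)C | intermediate |
| 4 | diepoxy iodide | IC[C@@H]1O[C@@]1(C)CC[C@H]1OC1(C)C | intermediate |
| 5 | methyl acetoacetate | COC(=O)CC(C)=O | starting material |
| 6 | diepoxy (Z)-TBS enol ether | COC(=O)/C=C(\O[Si](C)(C)C(C)(C)C)CC[C@@H]1O[C@@]1(C)CC[C@H]1OC1(C)C | intermediate |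
| 7 | bicyclic β-keto ester | COC(=O)C1C(=O)CC[C@@H]2OC(C)(C)[C@H](O[Si](C)(C)C(C)(C)C)CC[C@@]12C | intermediate |
| 8 | enol triflate | COC(=O)C1=C(OS(=O)(=O)C(F)(F)F)CC[C@@H]2OC(C)(C)[C@H](O[Si](C)(C)C(C)(C)C)CC[C@@]12C | intermediate |
| 9 | tetrasubstituted enoate | COC(=O)C1=C(C)CC[C@@H]2OC(C)(C)[C@H](O[Si](C)(C)C(C)(C)C)CC[C@@]12C | intermediate |
| 10 | allylic alcohol | OCC1=C(C)CC[C@@H]2OC(C)(C)[C@H](O[Si](C)(C)C(C)(C)C)CC[C@@]12C | intermediate |
| 11 | allylic bromide | BrCC1=C(C)CC[C@@H]2OC(C)(C)[C@H](O[Si](C)(C)C(C)(C)C)CC[C@@]12C | intermediate |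
| 12 | bis-TBS dimer | C(C1=C(C)CC[C@@H]2OC(C)(C)[C@H](O[Si](C)(C)C(C)(C)C)CC[C@@]12C)CC1=C(C)CC[C@@H]2OC(C)(C)[C@H](O[Si](C)(C)C(C)(C)C)CC[C@@]12C | intermediate |
| 13 | C2-symmetric (3R,3'R)-diol | C(C1=C(C)CC[C@@H]2OC(C)(C)[C@H](O)CC[C@@]12C)CC1=C(C)CC[C@@H]2OC(C)(C)[C@H](O)CC[C@@]12C | intermediate |
| 14 | target | CC1=C(CCC2=C(C)CC[C@@H]3OC(C)(C)[C@H](O)CC[C@@]23C)[C@]2(C)CCC(=O)C(C)(C)O[C@H]2CC1 | target |

## Summary
Total steps: 12. Longest linear sequence: 12, from geraniol.

Three steps most likely to fail:

1. **Step 5 (cascade).**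
   - Risks: the β-silyloxyacrylate is a weak nucleophile, O-trapping or epoxide elimination may compete, and this C3/C5a relative configuration has no direct precedent.
   - Fallback: build the rings one at a time in reverse order.
     - Carry only the Sharpless epoxide forward (iodide of 2 plus the dianion).
     - Close the cyclohexanone by SnCl4-mediated C-cyclisation of the epoxy β-keto ester and advance it to the enoate.
     - Then Shi-epoxidise the prenyl tail and close the oxepane by acid-catalysed 7-endo hydroxy-epoxide opening at the tertiary carbon.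

2. **Step 4 (dianion plus epoxy iodide).**
   - Risks: epoxide opening, elimination, or furanylidene formation.
   - Fallback: form this C–C bond at the olefin stage.
     - Alkylate the dianion with geranyl bromide and mask the product as its methyl enol ether.
     - Epoxidise both alkenes with the ent-Shi ketone, which gives the 3S,5aS,9aS series, and run the same sequence to the dimer.
     - Oxidise both carbinols to the C2-symmetric dione and install 3R by mono-reduction with (S)-Me-CBS/BH3.

3. **Step 10 (homocoupling), which is also tied to the 50 % ceiling of step 12.**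
   - Fallback: a Biellmann-type heterocoupling.
     - Convert part of 11 to the allyl phenyl sulfone.
     - Alkylate its anion with a bromide that carries a different O3 protecting group.
     - Desulfonylate with Pd(dppp)Cl2/LiEt3BH.
     - Unmask and oxidise one carbinol selectively, which removes the statistical step.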